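The flavone is cut in ring C: C4, which bears only its oxygen and is bonded to C4a of ring A and to C3, can be supplied by carbon monoxide. One palladium-catalysed operation unites an ortho-iodophenol, CO and a terminal alkyne, forming C4a–C4, C4–C3 and O1–C2 and closing the pyranone. Ring A derives from 3,5-diisopropoxy-4-methylphenol, which is symmetric about its OH–methyl axis, so either ortho carbon gives the same iodide and the 6-methyl pattern is unambiguous. The alkyne is the (2'S,3'S)-trans-5'-ethynyl-2',3'-diaryldihydrobenzofuran pentabenzyl ether, made enantioselectively by a chiral sulfonium ylide annulation. C3 is then hydroxylated and methylated, and BCl3 removes all seven protecting groups.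

Key step: step 13

Conventions: primed locants are those of the dihydrobenzofuran within the flavone. G stands for the (2S,3S)-4,7-bis(benzyloxy)-3-[4-(benzyloxy)phenyl]-2-[3,5-bis(benzyloxy)phenyl]-2,3-dihydro-1-benzofuran-5-yl group (aryl groups trans).

Assumption: (1R,4R,5R)-isothiocineole is taken to give the (2S)-configured ylide-derived carbon, by analogy with the sense of its ylide epoxidations; if the opposite sense is found, the (1S,4S,5S) sulfide is used and nothing else changes.

Step 1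
Reactants: 1 2-methylresorcinol
Product: 2 1,3-diisopropoxy-2-methylbenzene
Conditions: 2-bromopropane, K2CO3, DMF, 70 °C
Reagents that add atoms: 2-bromopropane, CC(C)Br
Why: Williamson ether synthesis of both phenols; isopropyl ethers are chosen for ring A because they carry no aromatic C–H that could be borylated in step 2, resist the amide base of step 14 and fall to BCl3 in step 16.

Step 2
Reactants: 2 1,3-diisopropoxy-2-methylbenzene
Product: 4 3,5-diisopropoxy-4-methylphenol, via pinacol boronate 3 (not isolated)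
Conditions: [Ir(OMe)(cod)]2 (1 mol %), dtbpy (2 mol %), B2pin2 (0.6 equiv), THF, 80 °C; then aq. NaOH, 30% H2O2, 0 °C
Reagents that add atoms: bis(pinacolato)diboron, CC1(C)OB(OC1(C)C)B1OC(C)(C)C(C)(C)O1 (boron of 3); hydrogen peroxide, OO (phenol oxygen of 4)
Why: Iridium-catalysed aromatic C–H borylation is sterically governed, so boron should enter only at C5, the one ring C–H with no ortho substituent, and basic peroxide then converts the aryl boronate into the phenol at the same carbon.

Step 3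
Reactants: 4 3,5-diisopropoxy-4-methylphenol
Product: 5 2-iodo-3,5-diisopropoxy-4-methylphenol
Conditions: I2 (1.0 equiv), NaHCO3, THF–H2O, 0 °C
Reagents that add atoms: iodine, II
Why: Electrophilic aromatic iodination of an electron-rich phenol whose para carbon carries the methyl group and whose two ortho carbons are identical by symmetry, so one equivalent of iodine can give only this mono-iodide.

Step 4
Reactants: 6 2,5-dihydroxybenzaldehyde
Product: 7 2,5-bis(benzyloxy)benzaldehyde
Conditions: BnBr, K2CO3, DMF, 60 °C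
Reagents that add atoms: benzyl bromide, BrCc1ccccc1
Why: Williamson ether synthesis; warming overcomes the hydrogen bond of the 2-hydroxyl to the formyl group so that both phenols are benzylated.

Step 5
Reactants: 7 2,5-bis(benzyloxy)benzaldehyde
Product: 8 2,5-bis(benzyloxy)-4-bromobenzaldehyde
Conditions: Br2, NaOAc, AcOH, rt
Reagents that add atoms: bromine, BrBr
Why: Electrophilic aromatic bromination directed by the 5-alkoxy group to C4 (ortho to it, para to the formyl group), the site at which 2,5-dialkoxybenzaldehydes brominate, with acetate buffering the HBr so that the benzyl ethers survive.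

Step 6
Reactants: 8 2,5-bis(benzyloxy)-4-bromobenzaldehyde
Product: 10 2,5-bis(benzyloxy)-4-bromophenol, via aryl formate 9 (not isolated)
Conditions: mCPBA, CH2Cl2, rt; aq. NaHCO3 wash; then K2CO3 (cat.), MeOH, rt
Reagents that add atoms: 3-chloroperoxybenzoic acid, OOC(=O)c1cccc(Cl)c1
Why: Baeyer–Villiger (Dakin-type) oxidation in which the electron-rich aryl group migrates in preference to hydrogen, followed by methanolysis of the formate, which leaves the bromide and the benzyl ethers untouched.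

Step 7
Reactants: 10 2,5-bis(benzyloxy)-4-bromophenol; 11 4-(benzyloxy)benzaldehyde
Product: 12 3,6-bis(benzyloxy)-2-[[4-(benzyloxy)phenyl](hydroxy)methyl]-4-bromophenol (racemic)
Conditions: EtMgBr (1.0 equiv), Et2O, 0 °C; solvent change to toluene; then 11, rt
Reagents that add atoms: none
Why: Ortho-specific hydroxyalkylation of a bromomagnesium phenoxide, in which the magnesium-bound aldehyde is delivered through a cyclic transition state to the only free ortho carbon; the carbinol centre forms as a racemate, which does not matter because it becomes trigonal in step 10.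

Step 8
Reactants: 12 3,6-bis(benzyloxy)-2-[[4-(benzyloxy)phenyl](hydroxy)methyl]-4-bromophenol
Product: 13 3,6-bis(benzyloxy)-2-[[4-(benzyloxy)phenyl](4-methylbenzenesulfonyl)methyl]-4-bromophenol (racemic)
Conditions: 4-MeC6H4SO2Na, HCO2H–CH2Cl2, rt
Reagents that add atoms: sodium 4-methylbenzenesulfinate, Cc1ccc(cc1)S(=O)[O-].[Na+]
Why: Acid-promoted SN1 substitution of the doubly stabilised benzhydrylic alcohol by sulfinate at sulfur installs a leaving group that base can later expel from the phenoxide; the racemic sulfone carbon is likewise erased in step 10.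

Step 9
Reactants: 14 3,5-bis(benzyloxy)benzyl bromide; 15 (1R,4R,5R)-isothiocineole
Product: 16 (1R,4R,5R)-6-[3,5-bis(benzyloxy)benzyl]-4,7,7-trimethyl-6-thiabicyclo[3.2.1]octan-6-ium trifluoromethanesulfonate
Conditions: LiOTf, CH2Cl2–H2O, rt
Reagents that add atoms: lithium trifluoromethanesulfonate, [Li+].[O-]S(=O)(=O)C(F)(F)F
Why: SN2 S-alkylation of the sulfide by the benzylic bromide with bromide-to-triflate exchange in the two-phase medium; alkylation on the less hindered sulfur lone pair should give a single sulfonium diastereomer.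

Step 10
Reactants: 13 3,6-bis(benzyloxy)-2-[[4-(benzyloxy)phenyl](4-methylbenzenesulfonyl)methyl]-4-bromophenol; 16 the sulfonium triflate
Product: 19 G–Br [(2S,3S)-4,7-bis(benzyloxy)-3-[4-(benzyloxy)phenyl]-2-[3,5-bis(benzyloxy)phenyl]-5-bromo-2,3-dihydro-1-benzofuran], via ortho-quinone methide 17 (not isolated), via sulfonium ylide 18 (not isolated)
Conditions: Cs2CO3, MeCN–CH2Cl2, −20 °C to rt
Reagents that add atoms: none
Why: Formal [4+1] annulation of a sulfonium ylide with an ortho-quinone methide, in which carbonate expels sulfinate from the phenoxide of 13 to give 17 and deprotonates 16 to 18, the ylide adds to the exocyclic carbon and the phenoxide displaces the sulfide in a 5-exo-tet closure with inversion; the chiral sulfide fixes the ylide conformation and its attacking face, which should set C2 as (S), and the anti betaine that places the two aryl groups trans closes fastest, which sets C3 as (S).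

Step 11
Reactants: 19 G–Br
Product: 20 G–C≡C–SiMe3 [trimethyl(2-G-ethynyl)silane]
Conditions: Me3SiC≡CH, PdCl2(PhCN)2 (3 mol %), P(t-Bu)3 (6 mol %), CuI (2 mol %), i-Pr2NH, dioxane, rt to 50 °C
Reagents that add atoms: ethynyltrimethylsilane, C#C[Si](C)(C)C
Why: Sonogashira coupling in which the bulky electron-rich phosphine lets zerovalent palladium insert into the electron-rich, ortho-substituted aryl bromide under mild conditions while the silyl group blocks the second alkyne terminus; the stereocentres are not involved.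

Step 12
Reactants: 20 G–C≡C–SiMe3
Product: 21 G–C≡CH [(2S,3S)-4,7-bis(benzyloxy)-3-[4-(benzyloxy)phenyl]-2-[3,5-bis(benzyloxy)phenyl]-5-ethynyl-2,3-dihydro-1-benzofuran]
Conditions: K2CO3 (cat.), MeOH–THF, rt
Reagents that add atoms: none
Why: Protodesilylation of the alkynylsilane by catalytic methoxide, which leaves the ethers and both stereocentres unchanged.

Step 13
Reactants: 5 2-iodo-3,5-diisopropoxy-4-methylphenol; 21 G–C≡CH
Product: 24 2-G-5,7-diisopropoxy-6-methyl-4H-chromen-4-one (flavone without the C3 oxygen), via ynone 22 (not isolated), via diethylaminoenone 23 (not isolated)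
Conditions: PdCl2(dppf) (5 mol %), CO (10 bar), Et2NH–THF, 80 °C
Reagents that add atoms: carbon monoxide, [C-]#[O+] (C4 and its oxygen); diethylamine, CCNCC (only in intermediate 23)
Why: Zerovalent palladium formed in situ inserts into the carbon–iodine bond of 5, CO insertion gives the aroyl–palladium species, and amine-assisted transfer of the acetylide of 21 with reductive elimination gives ynone 22, so C4a–C4 and C4–C3 are made and C4 with its oxygen comes from CO. Diethylamine then adds to the ynone β-carbon to give enaminone 23, and the ortho phenol oxygen attacks the same carbon and expels the amine, forming O1–C2 and closing the pyranone by a six-membered addition–elimination (net 6-endo) instead of the 5-exo attack that would give an aurone. This is the known palladium-catalysed carbonylative coupling of ortho-iodophenols with terminal alkynes to flavones. No stereocentre is created, and C2' and C3' of 21 carry no site that amine base can epimerise. The step needs carbonylation to outrun direct alkynylation and amide formation, which CO pressure and the chelating phosphine favour, and it needs one regiochemical outcome in ring A, which is secured because 5 has a single free hydroxyl and its iodine sits on one of two equivalent ortho carbons of symmetric phenol 4, the para carbon being methylated.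

Step 14
Reactants: 24 2-G-5,7-diisopropoxy-6-methyl-4H-chromen-4-one
Product: 27 2-G-3-hydroxy-5,7-diisopropoxy-6-methyl-4H-chromen-4-one, via 3-lithioflavone 25 (not isolated), via flavone-3-boronate 26 (not isolated)
Conditions: LiN(i-Pr)2, THF, −78 °C; B(OMe)3, −78 to 0 °C; then AcOH, 30% H2O2, 0 °C to rt
Reagents that add atoms: lithium diisopropylamide, CC(C)[N-]C(C)C.[Li+] (lithium of 25); trimethyl borate, COB(OC)OC (boron of 26); hydrogen peroxide, OO (C3 oxygen of 27)
Why: C3 lithiation of a flavone (the chromone C3–H next to the carbonyl group is the most acidic site), borate trapping and peroxide-induced carbon-to-oxygen migration give the flavonol; the isopropyl and benzyl ethers tolerate the amide base at −78 °C and no stereocentre is formed.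

Step 15
Reactants: 27 2-G-3-hydroxy-5,7-diisopropoxy-6-methyl-4H-chromen-4-one
Product: 28 2-G-3-methoxy-5,7-diisopropoxy-6-methyl-4H-chromen-4-one
Conditions: MeI, K2CO3, DMF, rt
Reagents that add atoms: iodomethane, CI
Why: Williamson O-methylation of the acidic 3-hydroxyl, the only free OH in the molecule, under mild carbonate base.

Step 16
Reactants: 28 2-G-3-methoxy-5,7-diisopropoxy-6-methyl-4H-chromen-4-one
Product: 29 target, 2-[(2S,3S)-2-(3,5-dihydroxyphenyl)-4,7-dihydroxy-3-(4-hydroxyphenyl)-2,3-dihydro-1-benzofuran-5-yl]-5,7-dihydroxy-3-methoxy-6-methyl-4H-chromen-4-one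
Conditions: BCl3 (excess), C6HMe5, CH2Cl2, −78 to 0 °C; MeOH quench; argon, degassed work-up
Reagents that add atoms: none
Why: Lewis-acid ether cleavage in which BCl3 ionises the five aryl benzyl ethers at low temperature while pentamethylbenzene traps the benzyl cations (Friedel–Crafts) so that the electron-rich rings are not C-benzylated, and on warming cleaves the two isopropyl ethers; the 3-methoxyl (a methyl ether without peri chelation) and the C2'–O1' bond (its benzylic carbon bears a non-donating 3,5-dioxygenated aryl group) should survive with both stereocentres intact.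

Compound list
1 | 2-methylresorcinol | Cc1c(O)cccc1O | starting material
2 | 1,3-diisopropoxy-2-methylbenzene | Cc1c(OC(C)C)cccc1OC(C)C | intermediate
3 | 2-(3,5-diisopropoxy-4-methylphenyl)-4,4,5,5-tetramethyl-1,3,2-dioxaborolane | Cc1c(OC(C)C)cc(B2OC(C)(C)C(C)(C)O2)cc1OC(C)C | intermediate
4 | 3,5-diisopropoxy-4-methylphenol | Cc1c(OC(C)C)cc(O)cc1OC(C)C | intermediate
5 | 2-iodo-3,5-diisopropoxy-4-methylphenol | Cc1c(OC(C)C)cc(O)c(I)c1OC(C)C | intermediate
6 | 2,5-dihydroxybenzaldehyde | O=Cc1cc(O)ccc1O | starting material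
7 | 2,5-bis(benzyloxy)benzaldehyde | O=Cc1cc(OCc2ccccc2)ccc1OCc1ccccc1 | intermediate
8 | 2,5-bis(benzyloxy)-4-bromobenzaldehyde | O=Cc1cc(OCc2ccccc2)c(Br)cc1OCc1ccccc1 | intermediate
9 | 2,5-bis(benzyloxy)-4-bromophenyl formate | O=COc1cc(OCc2ccccc2)c(Br)cc1OCc1ccccc1 | intermediate
10 | 2,5-bis(benzyloxy)-4-bromophenol | Oc1cc(OCc2ccccc2)c(Br)cc1OCc1ccccc1 | intermediate
11 | 4-(benzyloxy)benzaldehyde | O=Cc1ccc(OCc2ccccc2)cc1 | starting material
12 | 3,6-bis(benzyloxy)-2-[[4-(benzyloxy)phenyl](hydroxy)methyl]-4-bromophenol, racemic | OC(c1ccc(OCc2ccccc2)cc1)c1c(O)c(OCc2ccccc2)cc(Br)c1OCc1ccccc1 | intermediate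
13 | 3,6-bis(benzyloxy)-2-[[4-(benzyloxy)phenyl](4-methylbenzenesulfonyl)methyl]-4-bromophenol, racemic | Cc1ccc(cc1)S(=O)(=O)C(c1ccc(OCc2ccccc2)cc1)c1c(O)c(OCc2ccccc2)cc(Br)c1OCc1ccccc1 | intermediate
14 | 3,5-bis(benzyloxy)benzyl bromide | BrCc1cc(OCc2ccccc2)cc(OCc2ccccc2)c1 | starting material
15 | (1R,4R,5R)-4,7,7-trimethyl-6-thiabicyclo[3.2.1]octane (isothiocineole) | C[C@@H]1CC[C@@H]2C[C@H]1SC2(C)C | starting material
16 | (1R,4R,5R)-6-[3,5-bis(benzyloxy)benzyl]-4,7,7-trimethyl-6-thiabicyclo[3.2.1]octan-6-ium trifluoromethanesulfonate (one diastereomer at sulfur, not specified) | C[C@@H]1CC[C@@H]2C[C@H]1[S+](Cc1cc(OCc3ccccc3)cc(OCc3ccccc3)c1)C2(C)C.[O-]S(=O)(=O)C(F)(F)F | intermediate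
17 | 2,5-bis(benzyloxy)-6-[[4-(benzyloxy)phenyl]methylidene]-4-bromocyclohexa-2,4-dien-1-one (ortho-quinone methide, alkene geometry not defined) | O=C1C(OCc2ccccc2)=CC(Br)=C(OCc2ccccc2)C1=Cc1ccc(OCc2ccccc2)cc1 | intermediate
18 | sulfonium ylide of 16 | C[C@@H]1CC[C@@H]2C[C@H]1[S+]([CH-]c1cc(OCc3ccccc3)cc(OCc3ccccc3)c1)C2(C)C | intermediate
19 | (2S,3S)-4,7-bis(benzyloxy)-3-[4-(benzyloxy)phenyl]-2-[3,5-bis(benzyloxy)phenyl]-5-bromo-2,3-dihydro-1-benzofuran (G–Br) | Brc1cc(OCc2ccccc2)c2c(c1OCc1ccccc1)[C@H](c1ccc(OCc3ccccc3)cc1)[C@@H](c1cc(OCc3ccccc3)cc(OCc3ccccc3)c1)O2 | intermediate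
20 | [[(2S,3S)-4,7-bis(benzyloxy)-3-[4-(benzyloxy)phenyl]-2-[3,5-bis(benzyloxy)phenyl]-2,3-dihydro-1-benzofuran-5-yl]ethynyl]trimethylsilane | C[Si](C)(C)C#Cc1cc(OCc2ccccc2)c2c(c1OCc1ccccc1)[C@H](c1ccc(OCc3ccccc3)cc1)[C@@H](c1cc(OCc3ccccc3)cc(OCc3ccccc3)c1)O2 | intermediate
21 | (2S,3S)-4,7-bis(benzyloxy)-3-[4-(benzyloxy)phenyl]-2-[3,5-bis(benzyloxy)phenyl]-5-ethynyl-2,3-dihydro-1-benzofuran | C#Cc1cc(OCc2ccccc2)c2c(c1OCc1ccccc1)[C@H](c1ccc(OCc3ccccc3)cc1)[C@@H](c1cc(OCc3ccccc3)cc(OCc3ccccc3)c1)O2 | intermediate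
22 | 3-G-1-(6-hydroxy-2,4-diisopropoxy-3-methylphenyl)prop-2-yn-1-one | Cc1c(OC(C)C)cc(O)c(c1OC(C)C)C(=O)C#Cc1cc(OCc2ccccc2)c2c(c1OCc1ccccc1)[C@H](c1ccc(OCc3ccccc3)cc1)[C@@H](c1cc(OCc3ccccc3)cc(OCc3ccccc3)c1)O2 | intermediate
23 | 3-(diethylamino)-3-G-1-(6-hydroxy-2,4-diisopropoxy-3-methylphenyl)prop-2-en-1-one (alkene geometry not defined) | CCN(CC)C(=CC(=O)c1c(O)cc(OC(C)C)c(C)c1OC(C)C)c1cc(OCc2ccccc2)c2c(c1OCc1ccccc1)[C@H](c1ccc(OCc3ccccc3)cc1)[C@@H](c1cc(OCc3ccccc3)cc(OCc3ccccc3)c1)O2 | intermediate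
24 | 2-G-5,7-diisopropoxy-6-methyl-4H-chromen-4-one | O=c1cc(-c2cc(OCc3ccccc3)c3c(c2OCc2ccccc2)[C@H](c2ccc(OCc4ccccc4)cc2)[C@@H](c2cc(OCc4ccccc4)cc(OCc4ccccc4)c2)O3)oc2cc(OC(C)C)c(C)c(OC(C)C)c12 | intermediate
25 | 2-G-3-lithio-5,7-diisopropoxy-6-methyl-4H-chromen-4-one | [Li]c1c(-c2cc(OCc3ccccc3)c3c(c2OCc2ccccc2)[C@H](c2ccc(OCc4ccccc4)cc2)[C@@H](c2cc(OCc4ccccc4)cc(OCc4ccccc4)c2)O3)oc2cc(OC(C)C)c(C)c(OC(C)C)c2c1=O | intermediate
26 | dimethyl (2-G-5,7-diisopropoxy-6-methyl-4-oxo-4H-chromen-3-yl)boronate | COB(OC)c1c(-c2cc(OCc3ccccc3)c3c(c2OCc2ccccc2)[C@H](c2ccc(OCc4ccccc4)cc2)[C@@H](c2cc(OCc4ccccc4)cc(OCc4ccccc4)c2)O3)oc2cc(OC(C)C)c(C)c(OC(C)C)c2c1=O | intermediate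
27 | 2-G-3-hydroxy-5,7-diisopropoxy-6-methyl-4H-chromen-4-one | Oc1c(-c2cc(OCc3ccccc3)c3c(c2OCc2ccccc2)[C@H](c2ccc(OCc4ccccc4)cc2)[C@@H](c2cc(OCc4ccccc4)cc(OCc4ccccc4)c2)O3)oc2cc(OC(C)C)c(C)c(OC(C)C)c2c1=O | intermediate
28 | 2-G-3-methoxy-5,7-diisopropoxy-6-methyl-4H-chromen-4-one | COc1c(-c2cc(OCc3ccccc3)c3c(c2OCc2ccccc2)[C@H](c2ccc(OCc4ccccc4)cc2)[C@@H](c2cc(OCc4ccccc4)cc(OCc4ccccc4)c2)O3)oc2cc(OC(C)C)c(C)c(OC(C)C)c2c1=O | intermediate
29 | 2-[(2S,3S)-2-(3,5-dihydroxyphenyl)-4,7-dihydroxy-3-(4-hydroxyphenyl)-2,3-dihydro-1-benzofuran-5-yl]-5,7-dihydroxy-3-methoxy-6-methyl-4H-chromen-4-one | COc1c(-c2cc(O)c3c(c2O)[C@H](c2ccc(O)cc2)[C@@H](c2cc(O)cc(O)c2)O3)oc2cc(O)c(C)c(O)c2c1=O | target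

Total step count: 16.
Longest linear sequence: 12 steps (steps 4–8 and 10–16, from 2,5-dihydroxybenzaldehyde).

Steps most likely to fail

Step 13. CO insertion may be outrun by direct alkynylation of the aryl–palladium species, which leads to a benzofuran after cyclisation. The hindered aroyl–palladium species may also be captured by diethylamine as an amide, or the ynone may close through the five-membered mode. The fallback builds the pyranone by the chalcone route; it sets out from bromide 19 and phenol 4 and comes back at flavone 24. Bromine–lithium exchange on 19 (n-BuLi, THF, −78 °C) gives the aryllithium G–Li F1, which DMF formylates to the aldehyde G–CHO F2. Phenol 4 is C-acetylated ortho to its hydroxyl (AcOH, BF3·OEt2, Friedel–Crafts; both ortho carbons are equivalent) to 1-(6-hydroxy-2,4-diisopropoxy-3-methylphenyl)ethan-1-one F3. Claisen–Schmidt condensation of F2 with F3 (KOH, EtOH–THF) gives the chalcone (E)-3-G-1-(6-hydroxy-2,4-diisopropoxy-3-methylphenyl)prop-2-en-1-one F4, and oxidative cyclisation (I2 cat., DMSO, 120 °C) gives 24.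

Step 10. Incomplete facial control of the semi-stabilised ylide or reversible addition to the quinone methide may erode enantiomeric and trans/cis purity, and ylide self-condensation may consume the salt. The fallback separates enantiomers instead of inducing them; it sets out from bromide 14 and sulfone 13 and comes back at 19. Bromide 14 alkylates tetrahydrothiophene (acetone, rt) to the achiral salt 1-[3,5-bis(benzyloxy)benzyl]thiolan-1-ium bromide F5. With Cs2CO3 in the presence of 13 this gives the thiolanium benzylide F6, which undergoes the same annulation through 17 to the racemic trans bromide F7. Preparative chromatography on a chiral stationary phase then separates 19 from its (2R,3R)-enantiomer F8.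

Step 14. The amide base may deprotonate other sites (C8–H between two oxygens, benzylic ether CH2, the C3' methine), or boron trapping of the hindered C3 anion may be slow. The fallback avoids base; it sets out from 24 and comes back at 27. DMDO (acetone–CH2Cl2, 0 °C) epoxidises the C2=C3 bond to the 2,3-epoxide of 24 F9. Catalytic TsOH then opens the epoxide at C2 with loss of the C3 proton, which gives flavonol 27.

Further compounds
F1 | step 13 | [(2S,3S)-4,7-bis(benzyloxy)-3-[4-(benzyloxy)phenyl]-2-[3,5-bis(benzyloxy)phenyl]-2,3-dihydro-1-benzofuran-5-yl]lithium | [Li]c1cc(OCc2ccccc2)c2c(c1OCc1ccccc1)[C@H](c1ccc(OCc3ccccc3)cc1)[C@@H](c1cc(OCc3ccccc3)cc(OCc3ccccc3)c1)O2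
F2 | step 13 | (2S,3S)-4,7-bis(benzyloxy)-3-[4-(benzyloxy)phenyl]-2-[3,5-bis(benzyloxy)phenyl]-2,3-dihydro-1-benzofuran-5-carbaldehyde | O=Cc1cc(OCc2ccccc2)c2c(c1OCc1ccccc1)[C@H](c1ccc(OCc3ccccc3)cc1)[C@@H](c1cc(OCc3ccccc3)cc(OCc3ccccc3)c1)O2
F3 | step 13 | 1-(6-hydroxy-2,4-diisopropoxy-3-methylphenyl)ethan-1-one | CC(=O)c1c(O)cc(OC(C)C)c(C)c1OC(C)C
F4 | step 13 | (E)-3-G-1-(6-hydroxy-2,4-diisopropoxy-3-methylphenyl)prop-2-en-1-one | O=C(/C=C/c1cc(OCc2ccccc2)c2c(c1OCc1ccccc1)[C@H](c1ccc(OCc3ccccc3)cc1)[C@@H](c1cc(OCc3ccccc3)cc(OCc3ccccc3)c1)O2)c1c(O)cc(OC(C)C)c(C)c1OC(C)C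
F5 | step 10 | 1-[3,5-bis(benzyloxy)benzyl]thiolan-1-ium bromide | [Br-].C1CC[S+](C1)Cc1cc(OCc2ccccc2)cc(OCc2ccccc2)c1
F6 | step 10 | 1-[3,5-bis(benzyloxy)benzyl]thiolan-1-ium ylide (thiolanium benzylide) | [CH-](c1cc(OCc2ccccc2)cc(OCc2ccccc2)c1)[S+]1CCCC1
F7 | step 10 | racemic trans-4,7-bis(benzyloxy)-3-[4-(benzyloxy)phenyl]-2-[3,5-bis(benzyloxy)phenyl]-5-bromo-2,3-dihydro-1-benzofuran (1:1 pair of enantiomers) | Brc1cc(OCc2ccccc2)c2c(c1OCc1ccccc1)[C@H](c1ccc(OCc3ccccc3)cc1)[C@@H](c1cc(OCc3ccccc3)cc(OCc3ccccc3)c1)O2.Brc1cc(OCc2ccccc2)c2c(c1OCc1ccccc1)[C@@H](c1ccc(OCc3ccccc3)cc1)[C@H](c1cc(OCc3ccccc3)cc(OCc3ccccc3)c1)O2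
F8 | step 10 | (2R,3R)-4,7-bis(benzyloxy)-3-[4-(benzyloxy)phenyl]-2-[3,5-bis(benzyloxy)phenyl]-5-bromo-2,3-dihydro-1-benzofuran | Brc1cc(OCc2ccccc2)c2c(c1OCc1ccccc1)[C@@H](c1ccc(OCc3ccccc3)cc1)[C@H](c1cc(OCc3ccccc3)cc(OCc3ccccc3)c1)O2
F9 | step 14 | 2-G-2,3-epoxy-5,7-diisopropoxy-6-methylchroman-4-one (epoxide centres as a mixture) | O=C1C2OC2(c2cc(OCc3ccccc3)c3c(c2OCc2ccccc2)[C@H](c2ccc(OCc4ccccc4)cc2)[C@@H](c2cc(OCc4ccccc4)cc(OCc4ccccc4)c2)O3)Oc2cc(OC(C)C)c(C)c(OC(C)C)c12
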